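The target forms from starting material and coupling partner, and in this flask neither is in solution at the start: the first comes off the solid, the second out of the gas.

solid substrate 0.17 M; second substrate 0.170 M; gas 21 mM (held); time 1.5 h

    starting material + coupling partner → target (k1 = 0.0149 L mol⁻¹ s⁻¹)
    second substrate + coupling partner → second product (k2 = 0.00203 L mol⁻¹ s⁻¹)
    starting material + second substrate → cross product (k3 = 2.48 × 10⁻⁴ L mol⁻¹ s⁻¹)
    coupling partner → decomposed reagent (k4 = 1.64 × 10⁻⁴ s⁻¹)
    gas ⇌ coupling partner, rate k5*(csat - [coupling partner]) (k5 = 9.40 × 10⁻⁴ s⁻¹, csat = 21 mM)
    solid substrate ⇌ starting material, rate k6*(cs6 - [starting material]) while solid is left; crystals form when [starting material] > cs6 (cs6 = 22 mM, k6 = 0.00609 s⁻¹)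

- solid, in amounts per volume of the solution: solid substrate
- at the start none of coupling partner is dissolved
- at the start none of the solid substrate is in solution
- what has only dissolved of solid substrate counts as not reacted
- starting material means what is dissolved; the solid is not counted in it
- the reaction counts as stopped when no species that holds the solid substrate changes by six tenths of a point or more over the second half of the time
- run time (flask): 1.5 h

* the state of affairs at 1.5 h: stopped, and by what, or still going (for what has run out or reacted, a solid counts together with what of it has only dissolved) (all of the solid substrate has reacted / forward and back rates have come level / it is still moving)
* part of the solid substrate that has turned into other species by 1.5 h (what has only dissolved does not count)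
* the target standing at 1.5 h, as a percentage of the solid substrate charged
* the starting material standing at 1.5 h, as a percentage of the solid substrate charged
* the cross product standing at 1.5 h, as a percentage of the solid substrate charged

A ladder of time scales orders the flask. The lowest rung is dissolution, with its time

τ_d = 2.74 min

Next comes the coupling partner, fed by transfer and lost to target, second product and decomposition. With starting material at its solubility and second substrate at its charge, it levels off after a lag τ_B at a plateau B*:

τ_B = 9.38 min, B* = 11.1 mM

Dissolution is quicker than this lag, so the solution holds a pool of starting material before much coupling partner has arrived. That pool drains to target and cross product with a pseudo-first-order constant k_T, and one turnover takes τ_T: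

k_T = 0.748 h⁻¹, τ_T = 1.34 h

This time is longer than the lag. While solid is left, dissolution balances the drain, and the pool stands at

A* = 21.3 mM

Counting the target's part from the end of the lag and the cross product's part from the start gives

N = 1.03

This N is the number of pool turnovers, the times the dissolved pool has been replaced by the asked time. Each turnover converts one pool, so the reckoning gives conversion 12.9 %, target 10.0 %, starting material 12.5 % and cross product 2.85 %. The top rung is emptying the charge, which by this reckoning takes about 10.7 h. That is longer than the run, so solid should remain and the flask should still be moving.

The forecast says it is still moving, with conversion 12.7 %, target 10.1 %, starting material 12.5 % and cross product 2.6 %, its conversion lying slightly under the reckoning above: “Target and cross product therefore keep forming at a nearly steady rate”.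

The simulation reads it is still moving, with conversion 12.7 %, target 10.1 %, starting material 12.5 % and cross product 2.60 %. Solid substrate still stands at 74.8 % of the charge at 1.50 h. Carried to the neighbour flask with 0.29 M of solid substrate, N over the larger charge gives 7.57 %, and that flask reads 7.46 %.

(The constants used here were chosen freely; what happens was integrated by code.)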